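**Retrosynthetic overview**

1. The oxirane is made last: the tertiary C3–O7 alkoxide of a 3-hydroxy-3-(hydroxymethyl)tetrahydrofuran displaces a sulfonate on C6 (forms C6–O7).
2. The tetrahydrofuran and both new centres come from one operation: Sharpless epoxidation of a (Z)-allylic 1,4-diol across C2=C3, then opening of that epoxide at benzylic C2 by the C5 hydroxyl (forms C3–O7 and O1–C2).
3. Feature used: in the tetrahydrofuran ring (O1–C2–C3–C4–C5) the spiro carbon C3 carries the oxirane oxygen O7 and the neighbouring benzylic C2 carries the ring oxygen O1 on the opposite face of the C2–C3 bond, with the C2 aryl cis to the oxirane carbon C6. This is the pattern left by anti opening of a C2–C3 epoxide of a Z olefin.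
4. The Z olefin comes from an (R)-β-benzyl-γ-butyrolactone by aldol–dehydration with a vanillin ester, E→Z photoisomerization and hydride reduction; C4 comes from Rh-catalysed asymmetric hydrogenation of a Stobbe half-ester.
5. Ring order: γ-lactone (temporary, step 3) → tetrahydrofuran (step 11) → oxirane (step 13).

Key step: step 11

Remark: atoms are numbered O1, C2 (aryl), C3 (spiro), C4 (benzyl), C5 in the tetrahydrofuran and C6, O7 in the oxirane. 3-(Benzyloxy)-4-methoxybenzaldehyde (O-benzylisovanillin) is taken as a purchased material. Both phenols are carried as acetates from step 10 on, so that the C2 aryl cannot stabilise a benzylic cation in step 11.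

**Route**

Step 1
Reactants: 1 3-(benzyloxy)-4-methoxybenzaldehyde; 2 diethyl succinate
Product: 3 (E)-4-[3-(benzyloxy)-4-methoxyphenyl]-3-(ethoxycarbonyl)but-3-enoic acid
Conditions: t-BuOK, t-BuOH, reflux; then HCl (aq)
Reagents that add atoms: none
Why: Stobbe condensation: the succinate enolate adds to the aldehyde, the alkoxide lactonises onto the distal ester and E1cB ring opening gives the (E)-half-ester with only the unconjugated carboxyl free; the benzyl ether tolerates the alkoxide base.

Step 2
Reactants: 3 (E)-4-[3-(benzyloxy)-4-methoxyphenyl]-3-(ethoxycarbonyl)but-3-enoic acid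
Product: 4 (3R)-3-[3-(benzyloxy)-4-methoxybenzyl]-4-ethoxy-4-oxobutanoic acid
Conditions: [Rh(cod)Cl]2 (0.25 mol%), (4S,5S)-MOD-DIOP (0.6 mol%), Et3N (1 equiv), H2 (3 atm), MeOH, 30 °C
Reagents that add atoms: none
Why: Asymmetric hydrogenation of the carboxylate-chelated itaconate-type olefin on monovalent rhodium; the (S,S)-configured MOD-DIOP ligand (DIOP with bis(4-methoxy-3,5-dimethylphenyl)phosphino groups) is the enantiomer that should set C4 as (R) in arylidenesuccinic half-esters (the antipodal ligand would give the enantiomer), and the homogeneous catalyst does not cleave the benzyl ether.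

Step 3
Reactants: 4 (3R)-3-[3-(benzyloxy)-4-methoxybenzyl]-4-ethoxy-4-oxobutanoic acid
Product: 6 (4R)-4-[3-(benzyloxy)-4-methoxybenzyl]dihydrofuran-2(3H)-one, via hydroxy acid 5 (not isolated)
Conditions: KOH (1 equiv), EtOH; CaCl2, NaBH4, EtOH, −10 °C → rt; then 3 M HCl, rt
Reagents that add atoms: none
Why: Chemoselective ester reduction then lactonisation: Ca(BH4)2 reduces the ethyl ester while the potassium carboxylate is inert, and acidification closes the γ-hydroxy acid to the γ-lactone; C4 is not touched.

Step 4
Reactants: 6 (4R)-4-[3-(benzyloxy)-4-methoxybenzyl]dihydrofuran-2(3H)-one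
Product: 7 (4R)-4-(3-hydroxy-4-methoxybenzyl)dihydrofuran-2(3H)-one
Conditions: H2 (1 atm), Pd/C (10%), EtOAc, rt
Reagents that add atoms: none
Why: Hydrogenolysis of the benzyl aryl ether over zerovalent palladium on carbon; at this stage there is no olefin and no other benzylic C–O bond.

Step 5
Reactants: 8 vanillin (4-hydroxy-3-methoxybenzaldehyde)
Product: 9 4-formyl-2-methoxyphenyl pivalate
Conditions: PivCl, Et3N, DMAP (cat.), CH2Cl2, 0 °C → rt
Reagents that add atoms: pivaloyl chloride CC(C)(C)C(Cl)=O
Why: O-Acylation of the phenol with nucleophilic catalysis; the hindered pivalate keeps the aldehyde electrophilic (no para-phenoxide) and resists the enolate of step 6.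

Step 6
Reactants: 7 (4R)-4-(3-hydroxy-4-methoxybenzyl)dihydrofuran-2(3H)-one; 9 4-formyl-2-methoxyphenyl pivalate
Product: 10 4-{hydroxy[(3S,4R)-4-(3-hydroxy-4-methoxybenzyl)-2-oxotetrahydrofuran-3-yl]methyl}-2-methoxyphenyl pivalate (both carbinol epimers)
Conditions: LiN(SiMe3)2 (2.2 equiv), THF, −78 °C; then 9, −78 °C; AcOH quench
Reagents that add atoms: none
Why: Aldol addition of the lithium phenoxide–enolate dianion of 7 to the aldehyde; C3 forms trans to the C4 benzyl group and the carbinol centre as a mixture, both being erased in step 7, and the pivalate is not attacked at −78 °C.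

Step 7
Reactants: 10 aldol adduct (both carbinol epimers)
Product: 12 (3E,4R)-4-(3-acetoxy-4-methoxybenzyl)-3-[3-methoxy-4-(pivaloyloxy)benzylidene]dihydrofuran-2(3H)-one, via bis-acetate 11 (not isolated)
Conditions: Ac2O, Et3N, DMAP (cat.), CH2Cl2, 0 °C → rt; then DBU, rt
Reagents that add atoms: acetic anhydride CC(=O)OC(C)=O
Why: O-Acetylation of the phenol and the aldol hydroxyl, then DBU-mediated E1cB elimination of acetate, should give the conjugated arylidene lactone as the thermodynamically preferred E isomer (aryl anti to the carbonyl).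

Step 8
Reactants: 12 (3E,4R)-arylidene lactone
Product: 13 (3Z,4R)-4-(3-acetoxy-4-methoxybenzyl)-3-[3-methoxy-4-(pivaloyloxy)benzylidene]dihydrofuran-2(3H)-one
Conditions: hν (365 nm LED), degassed MeCN (5 mM), rt; chromatography, recovered 12 re-irradiated
Reagents that add atoms: none
Why: E→Z photoisomerization of the cinnamoyl-type chromophore, a known behaviour of α-arylidene-γ-butyrolactones; at 365 nm the more planar E isomer should absorb more strongly, so the photostationary mixture should be enriched in the twisted Z isomer (aryl syn to the carbonyl), while the aryl esters do not absorb and C4 is unaffected.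

Step 9
Reactants: 13 (3Z,4R)-arylidene lactone
Product: 14 (2Z,3R)-2-(4-hydroxy-3-methoxybenzylidene)-3-(3-hydroxy-4-methoxybenzyl)butane-1,4-diol
Conditions: i-Bu2AlH (10 equiv), CH2Cl2, −78 → 0 °C; aq. KNaC4H4O6 (potassium sodium tartrate)
Reagents that add atoms: none
Why: 1,2-Reduction of the unsaturated lactone to the allylic 1,4-diol with retention of the Z geometry (no conjugate reduction with this hydride); the excess reagent also cleaves the aryl pivalate and aryl acetate, which is intended.

Step 10
Reactants: 14 (2Z,3R)-tetraol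
Product: 15 (2Z,3R)-2-(4-acetoxy-3-methoxybenzylidene)-3-(3-acetoxy-4-methoxybenzyl)butane-1,4-diol
Conditions: Ac2O (2.2 equiv), NaOH (2.5 equiv, aq), THF, 0 °C
Reagents that add atoms: acetic anhydride CC(=O)OC(C)=O
Why: Chemoselective phenol acetylation under Schotten–Baumann conditions (only the phenoxides are acylated, the primary hydroxyls are not), installing the para-acetoxy group that makes the C2 aryl a poor cation stabiliser.

Step 11
Reactants: 15 (2Z,3R)-2-(4-acetoxy-3-methoxybenzylidene)-3-(3-acetoxy-4-methoxybenzyl)butane-1,4-diol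
Product: 17 (2S,3S,4S)-2-(4-acetoxy-3-methoxyphenyl)-4-(3-acetoxy-4-methoxybenzyl)-3-(hydroxymethyl)tetrahydrofuran-3-ol, via epoxy diol 16 (not isolated)
Conditions: Ti(OiPr)4 (1.2 equiv), L-(+)-diethyl tartrate (1.4 equiv), t-BuOOH (2 equiv, in decane), 4 Å MS, CH2Cl2, −20 °C; then CSA (10 mol%), CH2Cl2, 0 °C
Reagents that add atoms: tert-butyl hydroperoxide CC(C)(C)OO
Why: Sharpless asymmetric epoxidation: the C6 allylic alkoxide binds the tetravalent titanium–L-(+)-tartrate complex and peroxide oxygen is delivered to the face of C2=C3 that makes C3 (S), the same sense that converts (E)-hex-2-en-1-ol into its (2S,3S)-epoxide, giving epoxy diol 16 with aryl and C6 still cis. The Lewis acid, completed by CSA, then activates the oxirane and the C5 hydroxyl attacks benzylic C2 from the side opposite O7; the closest known reaction type is the acid-mediated cyclisation of 3,4-epoxy alcohols to 3-hydroxytetrahydrofurans. The tetrahydrofuran ring (O1, C2–C5) closes in a 5-endo mode with respect to the epoxide, the alternative attack at C3 being a 4-exo closure to an oxetane. C3 is controlled by the tartrate (reagent control, the resident C4 centre making any wrong-face product a separable diastereomer) and C2 by the Z geometry combined with inversion. The step needs direction by the allylic and not the homoallylic hydroxyl, secured by the much faster epoxidation of allylic alkoxides on titanium, and SN2 rather than SN1 opening at C2, secured by the para-acetoxy group, which removes the cation stabilisation that a free or silylated para-oxygen would give.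

Step 12
Reactants: 17 (2S,3S,4S)-tetrahydrofuran diol
Product: 18 [(2S,3S,4S)-2-(4-acetoxy-3-methoxyphenyl)-4-(3-acetoxy-4-methoxybenzyl)-3-hydroxytetrahydrofuran-3-yl]methyl 4-methylbenzenesulfonate
Conditions: TsCl (1.1 equiv), Et3N (1.2 equiv), Bu2SnO (5 mol%), CH2Cl2, rt
Reagents that add atoms: p-toluenesulfonyl chloride Cc1ccc(cc1)S(Cl)(=O)=O
Why: Tin-catalysed selective sulfonylation: the stannylene acetal of the 1,2-diol directs tosylation to the primary C6 hydroxyl, the tertiary C3 hydroxyl is inert, and without a nucleophilic acyl-transfer catalyst the aryl acetates stay in place.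

Step 13
Reactants: 18 primary tosylate
Product: 20 CNP0184956.1 = (3S,4S,7S)-4-(4-hydroxy-3-methoxyphenyl)-7-(3-hydroxy-4-methoxybenzyl)-1,5-dioxaspiro[2.4]heptane, via bis-phenol tosylate 19 (not isolated)
Conditions: K2CO3 (3 equiv), MeOH, 0 °C → rt; then NH4Cl (aq)
Reagents that add atoms: none
Why: Methanolysis of both aryl acetates and intramolecular Williamson displacement (3-exo-tet) of the primary tosylate by the C3 alkoxide should close the oxirane with C3 unchanged, since only the C6–O7 bond is formed; neutralisation returns the free phenols.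

**Compound list**

1 | 3-(benzyloxy)-4-methoxybenzaldehyde | COc1ccc(C=O)cc1OCc1ccccc1 | starting material
2 | diethyl succinate | CCOC(=O)CCC(=O)OCC | starting material
3 | (E)-4-[3-(benzyloxy)-4-methoxyphenyl]-3-(ethoxycarbonyl)but-3-enoic acid | CCOC(=O)/C(CC(=O)O)=C/c1ccc(OC)c(OCc2ccccc2)c1 | intermediate
4 | (3R)-3-[3-(benzyloxy)-4-methoxybenzyl]-4-ethoxy-4-oxobutanoic acid | CCOC(=O)[C@@H](CC(=O)O)Cc1ccc(OC)c(OCc2ccccc2)c1 | intermediate
5 | (3R)-3-[3-(benzyloxy)-4-methoxybenzyl]-4-hydroxybutanoic acid (present as its carboxylate salt) | OC[C@@H](CC(=O)O)Cc1ccc(OC)c(OCc2ccccc2)c1 | intermediate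
6 | (4R)-4-[3-(benzyloxy)-4-methoxybenzyl]dihydrofuran-2(3H)-one | COc1ccc(C[C@H]2COC(=O)C2)cc1OCc3ccccc3 | intermediate
7 | (4R)-4-(3-hydroxy-4-methoxybenzyl)dihydrofuran-2(3H)-one | COc1ccc(C[C@H]2COC(=O)C2)cc1O | intermediate
8 | vanillin | COc1cc(C=O)ccc1O | starting material
9 | 4-formyl-2-methoxyphenyl pivalate | COc1cc(C=O)ccc1OC(=O)C(C)(C)C | intermediate
10 | 4-{hydroxy[(3S,4R)-4-(3-hydroxy-4-methoxybenzyl)-2-oxotetrahydrofuran-3-yl]methyl}-2-methoxyphenyl pivalate, 3,4-trans, both carbinol epimers | COc1ccc(C[C@H]2COC(=O)[C@@H]2C(O)c3ccc(OC(=O)C(C)(C)C)c(OC)c3)cc1O | intermediate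
11 | bis-acetate of 10 (aryl acetate and benzylic acetate), both carbinol epimers | COc1ccc(C[C@H]2COC(=O)[C@@H]2C(OC(C)=O)c3ccc(OC(=O)C(C)(C)C)c(OC)c3)cc1OC(C)=O | intermediate
12 | (3E,4R)-4-(3-acetoxy-4-methoxybenzyl)-3-[3-methoxy-4-(pivaloyloxy)benzylidene]dihydrofuran-2(3H)-one | COc1ccc(C[C@H]2COC(=O)/C2=C/c3ccc(OC(=O)C(C)(C)C)c(OC)c3)cc1OC(C)=O | intermediate
13 | (3Z,4R)-4-(3-acetoxy-4-methoxybenzyl)-3-[3-methoxy-4-(pivaloyloxy)benzylidene]dihydrofuran-2(3H)-one | COc1ccc(C[C@H]2COC(=O)/C2=C\c3ccc(OC(=O)C(C)(C)C)c(OC)c3)cc1OC(C)=O | intermediate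
14 | (2Z,3R)-2-(4-hydroxy-3-methoxybenzylidene)-3-(3-hydroxy-4-methoxybenzyl)butane-1,4-diol | COc1ccc(C[C@@H](CO)/C(CO)=C/c2ccc(O)c(OC)c2)cc1O | intermediate
15 | (2Z,3R)-2-(4-acetoxy-3-methoxybenzylidene)-3-(3-acetoxy-4-methoxybenzyl)butane-1,4-diol (key-step precursor) | COc1ccc(C[C@@H](CO)/C(CO)=C/c2ccc(OC(C)=O)c(OC)c2)cc1OC(C)=O | intermediate
16 | [(2S,3R)-3-(4-acetoxy-3-methoxyphenyl)-2-[(2S)-1-(3-acetoxy-4-methoxyphenyl)-3-hydroxypropan-2-yl]oxiran-2-yl]methanol (route numbering: C2 R, C3 S, C4 S; aryl and CH2OH cis on the oxirane) | COc1ccc(C[C@@H](CO)[C@@]2(CO)O[C@@H]2c3ccc(OC(C)=O)c(OC)c3)cc1OC(C)=O | intermediate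
17 | (2S,3S,4S)-2-(4-acetoxy-3-methoxyphenyl)-4-(3-acetoxy-4-methoxybenzyl)-3-(hydroxymethyl)tetrahydrofuran-3-ol (key-step product) | COc1ccc(C[C@H]2CO[C@@H](c3ccc(OC(C)=O)c(OC)c3)[C@@]2(O)CO)cc1OC(C)=O | intermediate
18 | [(2S,3S,4S)-2-(4-acetoxy-3-methoxyphenyl)-4-(3-acetoxy-4-methoxybenzyl)-3-hydroxytetrahydrofuran-3-yl]methyl 4-methylbenzenesulfonate | COc1ccc(C[C@H]2CO[C@@H](c3ccc(OC(C)=O)c(OC)c3)[C@@]2(O)COS(=O)(=O)c4ccc(C)cc4)cc1OC(C)=O | intermediate
19 | [(2S,3S,4S)-3-hydroxy-2-(4-hydroxy-3-methoxyphenyl)-4-(3-hydroxy-4-methoxybenzyl)tetrahydrofuran-3-yl]methyl 4-methylbenzenesulfonate | COc1ccc(C[C@H]2CO[C@@H](c3ccc(O)c(OC)c3)[C@@]2(O)COS(=O)(=O)c4ccc(C)cc4)cc1O | intermediate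
20 | CNP0184956.1, (3S,4S,7S)-4-(4-hydroxy-3-methoxyphenyl)-7-(3-hydroxy-4-methoxybenzyl)-1,5-dioxaspiro[2.4]heptane | COc1ccc(C[C@H]2CO[C@@H](c3ccc(O)c(OC)c3)[C@@]23CO3)cc1O | target

**Step count**

Total: 13 steps. Longest linear sequence: 12 steps (1 → 3 → 4 → 6 → 7 → 10 → 12 → 13 → 14 → 15 → 17 → 18 → 20); step 5 is the one-step side branch.

**Steps most likely to fail**

Step 11. Oxygen may be transferred to the wrong olefin face, because a Z-aryl, 2-branched allylic alcohol is a slow and weakly discriminating substrate for titanium tartrate and the homoallylic C5 hydroxyl can also bind titanium. Ionisation at C2 before ring closure would in addition erode the C2 configuration. The fallback replaces hydroxyl-directed titanium chemistry by a non-directed dioxirane epoxidation on a protected olefin. Setting out from 15, both primary hydroxyls are silylated (Et3SiCl, imidazole, CH2Cl2) to give the bis(triethylsilyl) ether F1. F1 is epoxidised with the dioxirane of the D-fructose-derived Shi ketone (ketone in stoichiometric amount, KHSO5, NaHCO3 buffer at pH 7–8 so that the aryl acetates survive, MeCN/dimethoxymethane/water, 0 °C). The spiro transition state of this ketone gives the (R)-benzylic carbon with trans-β-substituted and trisubstituted styrenes, so it should deliver the silylated epoxide F2 with the same C2 and C3 configuration as 16. HF·pyridine in THF then removes both silyl groups and catalytic CSA completes the attack of the freed C5 hydroxyl on C2, rejoining the route at 17.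

Step 8. The photostationary composition may be unfavourable, and [2+2] dimerisation or photo-Fries migration of the aryl esters may compete, so that the Z isomer stays scarce. The fallback is a kinetically Z-selective olefination in place of photochemical equilibration. Setting out from 7, the phenol is pivaloylated (PivCl, Et3N, DMAP) to give the lactone pivalate F3. Its lithium enolate (LiN(i-Pr)2, THF, −78 °C) is trapped on carbon with (PhO)2PCl and the product is oxidised with H2O2 to the α-(diphenoxyphosphoryl) lactone F4. Deprotonation (NaH, THF, −78 → 0 °C) and reaction with aldehyde 9 is an Ando-type Horner–Wadsworth–Emmons olefination, in which diaryl phosphonates place the aldehyde substituent cis to the carbonyl; it should give the (Z)-arylidene lactone bis-pivalate F5. Excess i-Bu2AlH as in step 9 reduces the lactone and removes both pivalates, rejoining the route at 14.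

Step 13. Displacement at the neopentyl-type C6 may be slow in methanolic carbonate, which would leave the phenoxides long enough to be alkylated intermolecularly or to open the benzylic C2–O1 bond through a quinone methide. The fallback separates ring closure from deprotection and closes the oxirane without base. Setting out from 17, cyclodehydration of the 1,2-diol under Mitsunobu conditions (PPh3, diisopropyl azodicarboxylate, toluene, rt) activates the primary C6 oxygen, which is displaced by the tertiary C3 hydroxyl, and gives the spiro-epoxide diacetate F6. Brief hydrazinolysis (N2H4·H2O, THF, 0 °C) then cleaves the two aryl acetates without alkoxide and gives 20.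

**Further compounds**

F1 | step 11 | (2Z,3R)-2-(4-acetoxy-3-methoxybenzylidene)-3-(3-acetoxy-4-methoxybenzyl)butane-1,4-diol bis(triethylsilyl) ether | COc1ccc(C[C@@H](CO[Si](CC)(CC)CC)/C(CO[Si](CC)(CC)CC)=C/c2ccc(OC(C)=O)c(OC)c2)cc1OC(C)=O
F2 | step 11 | bis(triethylsilyl) ether of epoxy diol 16 | COc1ccc(C[C@@H](CO[Si](CC)(CC)CC)[C@@]2(CO[Si](CC)(CC)CC)O[C@@H]2c3ccc(OC(C)=O)c(OC)c3)cc1OC(C)=O
F3 | step 8 | 2-methoxy-5-{[(3R)-5-oxotetrahydrofuran-3-yl]methyl}phenyl pivalate | COc1ccc(C[C@H]2COC(=O)C2)cc1OC(=O)C(C)(C)C
F4 | step 8 | 5-{[(3S)-4-(diphenoxyphosphoryl)-5-oxotetrahydrofuran-3-yl]methyl}-2-methoxyphenyl pivalate (epimers at the phosphorus-bearing carbon) | COc1ccc(C[C@H]2COC(=O)C2P(=O)(Oc3ccccc3)Oc4ccccc4)cc1OC(=O)C(C)(C)C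
F5 | step 8 | (3Z,4R)-3-[3-methoxy-4-(pivaloyloxy)benzylidene]-4-[4-methoxy-3-(pivaloyloxy)benzyl]dihydrofuran-2(3H)-one | COc1ccc(C[C@H]2COC(=O)/C2=C\c3ccc(OC(=O)C(C)(C)C)c(OC)c3)cc1OC(=O)C(C)(C)C
F6 | step 13 | (3S,4S,7S)-4-(4-acetoxy-3-methoxyphenyl)-7-(3-acetoxy-4-methoxybenzyl)-1,5-dioxaspiro[2.4]heptane | COc1ccc(C[C@H]2CO[C@@H](c3ccc(OC(C)=O)c(OC)c3)[C@@]23CO3)cc1OC(C)=O
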